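The route rests on cutting ring C at C3–C4. In the target the C4 ketone sits on C4a, ortho to the O1-bearing C8a, so ring C is an isomer of a benzaldehyde whose formyl carbon is C4 and whose ortho oxygen O1 carries C2=C3 as a 1-arylvinyl ether. A cationic monovalent rhodium catalyst with a chiral bisphosphine adds the formyl C–H bond across this alkene: one isomerisation forms C3–C4, closes ring C and sets C2. The precursor is achiral, already carries the C8 prenyl group, and has O5, O7 and O4′ as MOM ethers. O5 is capped because a rhodium-bound C5 phenoxide would hold the metal on the side of C4 turned away from the alkene.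

Key step: step 7

Assumption: the sense of induction of the ligand cannot be derived by analogy for this substrate class. DTBM-SEGPHOS is used as whichever of the two commercial antipodes gives the (2S) product in a first trial.
Atom labels (O1, C2 to C8a, primes for ring B) follow flavanone numbering in all intermediates.

Step 1
Reactants: 1 2,4,6-trihydroxybenzaldehyde; 2 prenyl bromide (1-bromo-3-methylbut-2-ene)
Product: 3 2,4,6-trihydroxy-3-prenylbenzaldehyde
Conditions: KOH (1 equiv), H2O/MeOH, 0 °C → rt, N2, 1 in excess
Reagents that add atoms: none
Why: C-alkylation of an ambident phloroglucinol phenoxide: in protic medium the oxygen atoms are solvated, so the soft allylic bromide is attacked by a ring carbon, C3 and C5 are equivalent so only one mono-C-prenyl product can form, and an excess of cheap 1 holds back a second alkylation.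

Step 2
Reactants: 3 2,4,6-trihydroxy-3-prenylbenzaldehyde
Product: 4 2-hydroxy-4,6-bis(methoxymethoxy)-3-prenylbenzaldehyde
Conditions: MOMCl (2.1 equiv), iPr2NEt, CH2Cl2, 0 °C
Reagents that add atoms: chloromethyl methyl ether (MOMCl), COCCl
Why: MOM protection (O-alkylation with an α-chloro ether) under site control: the 4-OH is the most acidic and the 6-OH has a free neighbour, whereas the 2-OH is flanked by formyl and prenyl groups and keeps the hydrogen bond to the carbonyl oxygen, so it should stay free, as is usual for 3-alkyl-2,4,6-trihydroxyaryl carbonyl compounds.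

Step 3
Reactants: 5 2-methoxy-4-vinylphenol (4-vinylguaiacol)
Product: 6 2-methoxy-1-(methoxymethoxy)-4-vinylbenzene
Conditions: MOMCl, iPr2NEt, CH2Cl2, 0 °C → rt
Reagents that add atoms: chloromethyl methyl ether (MOMCl), COCCl
Why: Standard MOM protection of a phenol, which removes the acidic proton and the quinone-methide pathway of the vinylphenol and matches the groups on ring A for a single final deprotection.

Step 4
Reactants: 6 2-methoxy-1-(methoxymethoxy)-4-vinylbenzene
Product: 7 (±)-2-bromo-1-[3-methoxy-4-(methoxymethoxy)phenyl]ethanol
Conditions: NBS, THF/H2O, 0 °C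
Reagents that add atoms: N-bromosuccinimide, O=C1CCC(=O)N1Br; water, O
Why: Bromohydrin formation: the bromonium ion of the electron-rich styrene is opened by water at the benzylic carbon (Markovnikov), which puts bromine on the terminal carbon, and the new centre is racemic and is erased in step 6.

Step 5
Reactants: 4 2-hydroxy-4,6-bis(methoxymethoxy)-3-prenylbenzaldehyde; 7 (±)-2-bromo-1-[3-methoxy-4-(methoxymethoxy)phenyl]ethanol
Product: 8 (±)-2-{2-bromo-1-[3-methoxy-4-(methoxymethoxy)phenyl]ethoxy}-4,6-bis(methoxymethoxy)-3-prenylbenzaldehyde
Conditions: PPh3, DIAD, THF, 0 °C → rt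
Reagents that add atoms: none
Why: Mitsunobu etherification: the salicylaldehyde-type phenol is acidic enough to protonate the betaine and displaces the activated benzylic oxyphosphonium group, the neutral medium leaves the primary bromide, aldehyde, prenyl and MOM groups alone, and the configuration of the new O1–C2 centre does not matter (racemic, erased in step 6).

Step 6
Reactants: 8 (±)-2-{2-bromo-1-[3-methoxy-4-(methoxymethoxy)phenyl]ethoxy}-4,6-bis(methoxymethoxy)-3-prenylbenzaldehyde
Product: 9 4,6-bis(methoxymethoxy)-2-({1-[3-methoxy-4-(methoxymethoxy)phenyl]vinyl}oxy)-3-prenylbenzaldehyde (achiral)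
Conditions: KOtBu (1.5 equiv), THF, 0 °C; chromatography on Et3N-deactivated silica
Reagents that add atoms: none
Why: E2 dehydrobromination of a β-bromo ether, the classical entry to vinyl ethers: the benzylic C2–H is the only hydrogen β to bromide, bromide is a far better leaving group than the aryloxide, and the non-enolisable aldehyde, the MOM ethers and the prenyl group tolerate KOtBu at 0 °C.

Step 7
Reactants: 9 4,6-bis(methoxymethoxy)-2-({1-[3-methoxy-4-(methoxymethoxy)phenyl]vinyl}oxy)-3-prenylbenzaldehyde
Product: 10 (2S)-5,7-bis(methoxymethoxy)-2-[3-methoxy-4-(methoxymethoxy)phenyl]-8-prenylchroman-4-one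
Conditions: [Rh(cod)2]BF4 (5 mol %), DTBM-SEGPHOS (5.5 mol %) of the appropriate hand, precatalyst hydrogenated (H2) and purged with Ar before 9 is added; 2,6-di-tert-butyl-4-methylpyridine (10 mol %), 4 Å MS, acetone, 40 °C
Reagents that add atoms: none
Why: Proposed new method: the cationic monovalent rhodium bisphosphine fragment binds the C2=C3 alkene, inserts into the adjacent formyl C–H bond, passes the hydride to C2 to give a primary alkyl in a seven-membered rhodacycle (Rh, C4, C4a, C8a, O1, C2, C3), and C3–C4 reductive elimination releases the ketone and the catalyst. The closest known reaction type is the rhodium/chiral bisphosphine enantioselective intramolecular hydroacylation of 1,1-disubstituted alkenes (2-isopropenylbenzaldehydes to 3-substituted indanones, ortho-(2-substituted allyl)benzaldehydes to 3-substituted tetralones), and an oxygen-linked 1-arylvinyl ether has not been shown to react this way. Ring C closes in a formal 6-endo-trig mode, both alkene carbons ending inside the ring. The C2 stereocentre is set by the ligand, which decides which alkene face lies against the Rh–H bond during hydride migration, and C2 is not touched in the bond-forming elimination. The step needs hydride delivery to C2 and not to C3 (which would lead through a tertiary alkyl rhodium to a five-membered ring), and the 1,1-disubstitution secures this, while the lack of allylic hydrogens rules out alkene migration, the endocyclic position of O1 keeps Rh–C3–C2–O1 away from the syn-periplanar geometry of β-aryloxide elimination, the C8 prenyl group pushes the vinyl ether towards the formyl group, and its trisubstituted alkene cannot reach the acyl rhodium centre. O5 is a neutral MOM ether because an O5,C4 phenoxide chelate would place rhodium anti to C8a about the C4–C4a bond, nearly 5 Å from O1 and beyond the reach of the O1–C2=C3 tether, whereas the ether oxygens are hemilabile donors that can fill the site needed for decarbonylation and then let go, and the absence of any acidic proton together with the hindered pyridine protects the acid-labile enol ether.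

Step 8
Reactants: 10 (2S)-5,7-bis(methoxymethoxy)-2-[3-methoxy-4-(methoxymethoxy)phenyl]-8-prenylchroman-4-one
Product: 11 (2S)-5,7-dihydroxy-2-(4-hydroxy-3-methoxyphenyl)-8-prenylchroman-4-one (target, CNP0266453.1)
Conditions: HCl in MeOH (1.25 M), 0 °C → rt
Reagents that add atoms: none
Why: Acid-catalysed acetal exchange with methanol (MOM cleavage), well tried on prenylated flavanones: all three groups leave in one operation, the carbonyl-assisted 5-O-MOM first, and mild acid at or below room temperature should avoid both addition of the 7-OH to the prenyl alkene and opening of the O1–C2 bond, so the C2 configuration, never exposed to base, is kept.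

Compound list
1 | 2,4,6-trihydroxybenzaldehyde | O=Cc1c(O)cc(O)cc1O | starting material
2 | prenyl bromide (1-bromo-3-methylbut-2-ene) | CC(C)=CCBr | starting material
3 | 2,4,6-trihydroxy-3-prenylbenzaldehyde | O=Cc1c(O)cc(O)c(CC=C(C)C)c1O | intermediate
4 | 2-hydroxy-4,6-bis(methoxymethoxy)-3-prenylbenzaldehyde | O=Cc1c(OCOC)cc(OCOC)c(CC=C(C)C)c1O | intermediate
5 | 2-methoxy-4-vinylphenol (4-vinylguaiacol) | C=Cc1ccc(O)c(OC)c1 | starting material
6 | 2-methoxy-1-(methoxymethoxy)-4-vinylbenzene | C=Cc1ccc(OCOC)c(OC)c1 | intermediate
7 | (±)-2-bromo-1-[3-methoxy-4-(methoxymethoxy)phenyl]ethanol | OC(CBr)c1ccc(OCOC)c(OC)c1 | intermediate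
8 | (±)-2-{2-bromo-1-[3-methoxy-4-(methoxymethoxy)phenyl]ethoxy}-4,6-bis(methoxymethoxy)-3-prenylbenzaldehyde | O=Cc1c(OCOC)cc(OCOC)c(CC=C(C)C)c1OC(CBr)c2ccc(OCOC)c(OC)c2 | intermediate
9 | 4,6-bis(methoxymethoxy)-2-({1-[3-methoxy-4-(methoxymethoxy)phenyl]vinyl}oxy)-3-prenylbenzaldehyde | C=C(Oc1c(CC=C(C)C)c(OCOC)cc(OCOC)c1C=O)c1ccc(OCOC)c(OC)c1 | intermediate
10 | (2S)-5,7-bis(methoxymethoxy)-2-[3-methoxy-4-(methoxymethoxy)phenyl]-8-prenylchroman-4-one | COc1cc([C@@H]2CC(=O)c3c(OCOC)cc(OCOC)c(CC=C(C)C)c3O2)ccc1OCOC | intermediate
11 | (2S)-5,7-dihydroxy-2-(4-hydroxy-3-methoxyphenyl)-8-prenylchroman-4-one | COc1cc([C@@H]2CC(=O)c3c(O)cc(O)c(CC=C(C)C)c3O2)ccc1O | target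

Total step count: 8. Longest linear sequence: 6 steps (1, 2, 5, 6, 7, 8).

Steps most likely to fail

**Risk 1, step 7.**
- Several processes could compete. The acyl rhodium hydride may decarbonylate before the alkene inserts, or the hydride may go to C3. Facial selectivity may be poor, or β-aryloxide elimination may occur. The enol ether may also attack the aldehyde under trace acid, or the electron-rich arenes may bind and sequester the catalyst.
- The fallback uses known chemistry only, sets out from 2 and comes back at 10.
- Commercial 2,4,6-trihydroxyacetophenone is C-prenylated with 2 (KOH, H2O/MeOH) to 2,4,6-trihydroxy-3-prenylacetophenone F1. MOMCl/iPr2NEt then gives 2-hydroxy-4,6-bis(methoxymethoxy)-3-prenylacetophenone F2.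
- Commercial vanillin and MOMCl/iPr2NEt give 3-methoxy-4-(methoxymethoxy)benzaldehyde F3.
- Claisen–Schmidt condensation of F2 with F3 (KOH, EtOH, rt) gives the (E)-2′-hydroxy-4′,6′,4-tris(methoxymethoxy)-3-methoxy-3′-prenylchalcone F4. NaOAc in refluxing EtOH closes it by oxa-Michael addition to the racemic tris-MOM flavanone F5.
- F5 is resolved kinetically by asymmetric transfer hydrogenation (RuCl(p-cymene)[(R,R)-TsDPEN], HCO2H/Et3N, EtOAc, stopped near half conversion). This should reduce the (R)-ketone to the cis-(2R,4R)-flavan-4-ol F6 and leave 10, which is separated by chromatography.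

**Risk 2, step 5.**
- Coupling may be sluggish at the doubly flanked, hydrogen-bonded phenol. The activated electron-rich benzylic alcohol may also ionise and then eliminate instead of being substituted.
- The fallback replaces the redox condensation by a Williamson-type alkylation, sets out from 6 and comes back at 8.
- Br2 in CH2Cl2 at −78 °C adds to 6 to give 4-(1,2-dibromoethyl)-2-methoxy-1-(methoxymethoxy)benzene F7. The potassium phenoxide of 4 (K2CO3, DMF, rt) displaces only the strongly activated benzylic bromide, which gives 8.

**Risk 3, step 1.**
- O-alkylation, a second C-alkylation or geminal dialkylation of the very electron-rich ring may occur.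
- The fallback changes from phenoxide alkylation to Friedel–Crafts prenylation, sets out from 1 and comes back at 3.
- Compound 1 is treated with 2-methylbut-3-en-2-ol and BF3·OEt2 in dioxane at rt. The tertiary allylic alcohol ionises to the prenyl cation, which attacks a ring carbon of the neutral phenol. No phenoxide oxygen competes and no dearomatised dialkylation is possible. No new compound is made on this way.

Further compounds
F1 | step 7 | 2,4,6-trihydroxy-3-prenylacetophenone | CC(=O)c1c(O)cc(O)c(CC=C(C)C)c1O
F2 | step 7 | 2-hydroxy-4,6-bis(methoxymethoxy)-3-prenylacetophenone | CC(=O)c1c(OCOC)cc(OCOC)c(CC=C(C)C)c1O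
F3 | step 7 | 3-methoxy-4-(methoxymethoxy)benzaldehyde | COCOc1ccc(C=O)cc1OC
F4 | step 7 | (E)-2′-hydroxy-4′,6′,4-tris(methoxymethoxy)-3-methoxy-3′-prenylchalcone | COCOc1ccc(/C=C/C(=O)c2c(OCOC)cc(OCOC)c(CC=C(C)C)c2O)cc1OC
F5 | step 7 | racemic 5,7-bis(methoxymethoxy)-2-[3-methoxy-4-(methoxymethoxy)phenyl]-8-prenylchroman-4-one | COc1cc(C2CC(=O)c3c(OCOC)cc(OCOC)c(CC=C(C)C)c3O2)ccc1OCOC
F6 | step 7 | (2R,4R)-5,7-bis(methoxymethoxy)-2-[3-methoxy-4-(methoxymethoxy)phenyl]-8-prenylchroman-4-ol | COc1cc([C@H]2C[C@@H](O)c3c(OCOC)cc(OCOC)c(CC=C(C)C)c3O2)ccc1OCOC
F7 | step 5 | 4-(1,2-dibromoethyl)-2-methoxy-1-(methoxymethoxy)benzene | BrCC(Br)c1ccc(OCOC)c(OC)c1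
F0 | step 1 | none | none
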